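**Retrosynthetic overview**
1. Target 17 ⇐ tri-O-benzyl flavanone 16 by global hydrogenolysis (last step, no stereocentre touched).
2. The pyranone C ring is the only ring made and is closed last: C2–O1 bond by a chalcone-isomerase-like 6-endo oxa-Michael addition of the 2'-hydroxychalcone 15 under catalyst control, which sets 2S on the fully elaborated substrate.
3. Chalcone 15 ⇐ Claisen–Schmidt condensation of the A-ring acetophenone 14 with the B-ring aldehyde 12, which already carries the complete threo side chain.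
4. Side chain: C7–C8 bond and both stereocentres (7R,8R) by an Evans syn-glycolate aldol of the aryloxyacetyl imide 7 with 4-(benzyloxy)benzaldehyde; the C8–O–aryl bond comes from syringaldehyde and a chloroacetyl imide.
5. All three benzene rings are bought (phloroacetophenone, syringaldehyde, 4-(benzyloxy)benzaldehyde).

Assumption: the quinidine-derived squaramide is taken to give the 2S sense in step 8; if the first run gives 2R, the quinine-derived pseudo-enantiomer is used and nothing else changes.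

**Step 1**
Reactants: 1 (4S)-4-benzyl-1,3-oxazolidin-2-one; 2 chloroacetyl chloride
Product: 4 (4S)-4-benzyl-3-(chloroacetyl)-1,3-oxazolidin-2-one, via N-lithio oxazolidinone 3 (not isolated)
Conditions: n-BuLi, THF, −78 °C; then 2, −78 → 0 °C
Reagents that add atoms: none
Why: N-acylation of the lithiated oxazolidinone with an acid chloride is the standard loading of an Evans auxiliary and touches no stereocentre.

**Step 2**
Reactants: 4 (4S)-4-benzyl-3-(chloroacetyl)-1,3-oxazolidin-2-one; 5 syringaldehyde (4-hydroxy-3,5-dimethoxybenzaldehyde)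
Product: 6 (4S)-4-benzyl-3-[2-(4-formyl-2,6-dimethoxyphenoxy)acetyl]-1,3-oxazolidin-2-one
Conditions: K2CO3, MeCN, 60 °C
Reagents that add atoms: none
Why: Williamson ether synthesis, in which the hindered but soft phenoxide displaces the activated α-chloride of the imide by SN2 faster than it attacks either imide carbonyl.

**Step 3**
Reactants: 6 (4S)-4-benzyl-3-[2-(4-formyl-2,6-dimethoxyphenoxy)acetyl]-1,3-oxazolidin-2-one
Product: 7 (4S)-4-benzyl-3-{2-[4-(1,3-dioxolan-2-yl)-2,6-dimethoxyphenoxy]acetyl}-1,3-oxazolidin-2-one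
Conditions: TMSOCH2CH2OTMS, TMSOTf (5 mol%), CH2Cl2, −78 → −20 °C; pyridine quench
Reagents that add atoms: 1,2-bis(trimethylsilyloxy)ethane, C[Si](C)(C)OCCO[Si](C)(C)C
Why: Noyori acetalisation masks the aryl aldehyde at low temperature without touching the imide, so that it can neither intercept the boron enolate in step 4 nor be reduced in step 5, and doing it after O-alkylation avoids the labile acetal of a free para-hydroxybenzaldehyde.

**Step 4**
Reactants: 7 (4S)-4-benzyl-3-{2-[4-(1,3-dioxolan-2-yl)-2,6-dimethoxyphenoxy]acetyl}-1,3-oxazolidin-2-one; 8 4-(benzyloxy)benzaldehyde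
Product: 10 (4S)-4-benzyl-3-{(2S,3R)-3-[4-(benzyloxy)phenyl]-2-[4-(1,3-dioxolan-2-yl)-2,6-dimethoxyphenoxy]-3-hydroxypropanoyl}-1,3-oxazolidin-2-one, via Z-boron enolate 9 (not isolated)
Conditions: Bu2BOTf, iPr2NEt, CH2Cl2, −78 → 0 °C; then 8, −78 → 0 °C; pH 7 buffer, MeOH, 30% H2O2, 0 °C
Reagents that add atoms: none
Why: Evans syn-aldol (glycolate variant), in which the Z-boron enolate reacts through a closed Zimmerman–Traxler chair on the face not shielded by the auxiliary benzyl group, giving the 2,3-syn (threo) adduct and setting both side-chain centres (7R,8R after reduction) in one step.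

**Step 5**
Reactants: 10 (4S)-4-benzyl-3-{(2S,3R)-3-[4-(benzyloxy)phenyl]-2-[4-(1,3-dioxolan-2-yl)-2,6-dimethoxyphenoxy]-3-hydroxypropanoyl}-1,3-oxazolidin-2-one
Product: 12 4-{[(1R,2R)-1-[4-(benzyloxy)phenyl]-1,3-dihydroxypropan-2-yl]oxy}-3,5-dimethoxybenzaldehyde, via acetal diol 11 (not isolated)
Conditions: LiBH4, THF, 0 °C → rt; then 1 M aq. HCl, THF, 0 °C → rt, 30 min
Reagents that add atoms: water, O
Why: Reductive cleavage of the imide by LiBH4 gives the primary alcohol and releases the auxiliary, and the acidic quench hydrolyses the electron-rich aryl dioxolane under conditions too mild to ionise the β-aryloxy benzylic alcohol, so both stereocentres are kept.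

**Step 6**
Reactants: 13 2',4',6'-trihydroxyacetophenone
Product: 14 1-[2,4-bis(benzyloxy)-6-hydroxyphenyl]ethan-1-one
Conditions: BnBr (2.05 equiv), K2CO3, DMF, rt
Reagents that add atoms: benzyl bromide, BrCc1ccccc1
Why: Williamson benzylation takes the 4-OH and one ortho-OH, because the remaining ortho-OH is hydrogen-bonded to the ketone and is the least nucleophilic.

**Step 7**
Reactants: 12 4-{[(1R,2R)-1-[4-(benzyloxy)phenyl]-1,3-dihydroxypropan-2-yl]oxy}-3,5-dimethoxybenzaldehyde; 14 1-[2,4-bis(benzyloxy)-6-hydroxyphenyl]ethan-1-one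
Product: 15 (E)-1-[2,4-bis(benzyloxy)-6-hydroxyphenyl]-3-[4-({(1R,2R)-1-[4-(benzyloxy)phenyl]-1,3-dihydroxypropan-2-yl}oxy)-3,5-dimethoxyphenyl]prop-2-en-1-one
Conditions: KOH (50% aq.), EtOH, rt, 48 h; AcOH to pH 6 at 0 °C
Reagents that add atoms: none
Why: Claisen–Schmidt condensation (crossed aldol, E1cB dehydration) gives the E-chalcone, the non-phenolic β-aryl ether side chain is inert to hydroxide at room temperature, and in strong base the open chalcone phenolate is favoured so the ring closure is kept for step 8.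

**Step 8**
Reactants: 15 (E)-1-[2,4-bis(benzyloxy)-6-hydroxyphenyl]-3-[4-({(1R,2R)-1-[4-(benzyloxy)phenyl]-1,3-dihydroxypropan-2-yl}oxy)-3,5-dimethoxyphenyl]prop-2-en-1-one
Product: 16 (2S)-5,7-bis(benzyloxy)-2-[4-({(1R,2R)-1-[4-(benzyloxy)phenyl]-1,3-dihydroxypropan-2-yl}oxy)-3,5-dimethoxyphenyl]-2,3-dihydro-4H-chromen-4-one
Conditions: quinidine-derived squaramide (9-amino-9-deoxy-epi-quinidine 3,5-(CF3)2C6H3 squaramide, 10 mol%), PhCl, 25 °C
Reagents that add atoms: none
Why: Proposed new method: the quinuclidine nitrogen deprotonates the chelated 2'-OH while the squaramide N–H pair binds the enone carbonyl, so the phenoxide adds 6-endo to the Si face of C-β of the s-cis enone and the enolate is protonated by the quinuclidinium, which sets 2S under catalyst control far from the side-chain centres, and the weak amine base does not re-open the 5-O-benzyl flavanone at room temperature so the kinetic selectivity holds; the closest known reaction type is the cinchona (thio)urea-catalysed intramolecular oxa-Michael addition of 2'-hydroxychalcones and of alkylidene β-keto esters to flavanones, the abiotic copy of chalcone isomerase.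

**Step 9**
Reactants: 16 (2S)-5,7-bis(benzyloxy)-2-[4-({(1R,2R)-1-[4-(benzyloxy)phenyl]-1,3-dihydroxypropan-2-yl}oxy)-3,5-dimethoxyphenyl]-2,3-dihydro-4H-chromen-4-one
Product: 17 (2S)-2-[4-{[(1R,2R)-1,3-dihydroxy-1-(4-hydroxyphenyl)propan-2-yl]oxy}-3,5-dimethoxyphenyl]-5,7-dihydroxy-2,3-dihydro-4H-chromen-4-one
Conditions: H2 (1 atm), 10% Pd/C, EtOAc–MeOH, rt, stopped at full debenzylation
Reagents that add atoms: none
Why: Hydrogenolysis of the three aryl benzyl ethers over Pd/C under neutral conditions is much faster than reduction of the flavanone carbonyl or cleavage of the C2–O1 and C7–OH bonds, so all three stereocentres survive.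

**Compound list**
1 | (4S)-4-benzyl-1,3-oxazolidin-2-one | O=C1N[C@@H](Cc2ccccc2)CO1 | starting material
2 | chloroacetyl chloride | ClCC(Cl)=O | starting material
3 | lithium (4S)-4-benzyl-2-oxo-1,3-oxazolidin-3-ide (N-lithio oxazolidinone) | [Li]N1[C@@H](Cc2ccccc2)COC1=O | intermediate
4 | (4S)-4-benzyl-3-(chloroacetyl)-1,3-oxazolidin-2-one | O=C(CCl)N1[C@@H](Cc2ccccc2)COC1=O | intermediate
5 | syringaldehyde (4-hydroxy-3,5-dimethoxybenzaldehyde) | COc1cc(C=O)cc(OC)c1O | starting material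
6 | (4S)-4-benzyl-3-[2-(4-formyl-2,6-dimethoxyphenoxy)acetyl]-1,3-oxazolidin-2-one | COc1cc(C=O)cc(OC)c1OCC(=O)N1[C@@H](Cc2ccccc2)COC1=O | intermediate
7 | (4S)-4-benzyl-3-{2-[4-(1,3-dioxolan-2-yl)-2,6-dimethoxyphenoxy]acetyl}-1,3-oxazolidin-2-one | COc1cc(C2OCCO2)cc(OC)c1OCC(=O)N1[C@@H](Cc2ccccc2)COC1=O | intermediate
8 | 4-(benzyloxy)benzaldehyde | O=Cc1ccc(OCc2ccccc2)cc1 | starting material
9 | (Z)-O-dibutylboryl enolate of 7 (Z-boron enolate) | CCCCB(CCCC)O/C(=C\Oc1c(OC)cc(C2OCCO2)cc1OC)N1[C@@H](Cc2ccccc2)COC1=O | intermediate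
10 | (4S)-4-benzyl-3-{(2S,3R)-3-[4-(benzyloxy)phenyl]-2-[4-(1,3-dioxolan-2-yl)-2,6-dimethoxyphenoxy]-3-hydroxypropanoyl}-1,3-oxazolidin-2-one | COc1cc(C2OCCO2)cc(OC)c1O[C@H](C(=O)N1[C@@H](Cc2ccccc2)COC1=O)[C@H](O)c1ccc(OCc2ccccc2)cc1 | intermediate
11 | (1R,2R)-1-[4-(benzyloxy)phenyl]-2-[4-(1,3-dioxolan-2-yl)-2,6-dimethoxyphenoxy]propane-1,3-diol (acetal diol) | COc1cc(C2OCCO2)cc(OC)c1O[C@H](CO)[C@H](O)c1ccc(OCc2ccccc2)cc1 | intermediate
12 | 4-{[(1R,2R)-1-[4-(benzyloxy)phenyl]-1,3-dihydroxypropan-2-yl]oxy}-3,5-dimethoxybenzaldehyde | COc1cc(C=O)cc(OC)c1O[C@H](CO)[C@H](O)c1ccc(OCc2ccccc2)cc1 | intermediate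
13 | 2',4',6'-trihydroxyacetophenone | CC(=O)c1c(O)cc(O)cc1O | starting material
14 | 1-[2,4-bis(benzyloxy)-6-hydroxyphenyl]ethan-1-one | CC(=O)c1c(O)cc(OCc2ccccc2)cc1OCc1ccccc1 | intermediate
15 | (E)-1-[2,4-bis(benzyloxy)-6-hydroxyphenyl]-3-[4-({(1R,2R)-1-[4-(benzyloxy)phenyl]-1,3-dihydroxypropan-2-yl}oxy)-3,5-dimethoxyphenyl]prop-2-en-1-one | COc1cc(/C=C/C(=O)c2c(O)cc(OCc3ccccc3)cc2OCc2ccccc2)cc(OC)c1O[C@H](CO)[C@H](O)c1ccc(OCc2ccccc2)cc1 | intermediate
16 | (2S)-5,7-bis(benzyloxy)-2-[4-({(1R,2R)-1-[4-(benzyloxy)phenyl]-1,3-dihydroxypropan-2-yl}oxy)-3,5-dimethoxyphenyl]-2,3-dihydro-4H-chromen-4-one | COc1cc([C@@H]2CC(=O)c3c(OCc4ccccc4)cc(OCc4ccccc4)cc3O2)cc(OC)c1O[C@H](CO)[C@H](O)c1ccc(OCc2ccccc2)cc1 | intermediate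
17 | (2S)-2-[4-{[(1R,2R)-1,3-dihydroxy-1-(4-hydroxyphenyl)propan-2-yl]oxy}-3,5-dimethoxyphenyl]-5,7-dihydroxy-2,3-dihydro-4H-chromen-4-one | COc1cc([C@@H]2CC(=O)c3c(O)cc(O)cc3O2)cc(OC)c1O[C@H](CO)[C@H](O)c1ccc(O)cc1 | target

**Summary**
Total step count: 9.
Longest linear sequence: 8 (steps 1–5 and 7–9, from 1); step 6 is a one-step side branch.

**Steps most likely to fail, with fallbacks**

Step 8 (catalytic asymmetric ring closure). The catalyst may turn over slowly on this unactivated, hydrogen-bonded chalcone, the free diol may compete for the squaramide, and the selectivity at C-2 may be only moderate. The fallback gives up catalyst control. It sets out from 15, which is closed without stereocontrol at C-2 (NaOAc, EtOH, reflux) to a roughly 1:1 mixture of 16 and the (2R)-epimer of 16 F1. The two are diastereomers and are separated by preparative HPLC or SFC on a polysaccharide chiral phase. F1 is re-opened to 15 with KOH in EtOH and recycled. The fallback comes back to the route at 16.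

Step 9 (global hydrogenolysis). Over-reduction is possible: loss of the benzylic C7–OH, or opening of the C ring to the dihydrochalcone. The fallback replaces all benzyl ethers by allyl ethers, which are removed without hydrogen. It sets out from 7 and 13. The boron aldol of 7 is run with commercial 4-(allyloxy)benzaldehyde instead of 8 and gives the allyl-protected aldol adduct F2. LiBH4 reduction gives the allyl-protected acetal diol F3, which the acidic quench hydrolyses to the allyl-protected aldehyde diol F4. Compound 13 is O-allylated (allyl bromide, K2CO3, DMF) to 1-[2-hydroxy-4,6-bis(allyloxy)phenyl]ethan-1-one F5. Claisen–Schmidt condensation of F4 and F5 gives the tri-O-allyl chalcone F6, and the same catalytic oxa-Michael closure gives the tri-O-allyl flavanone F7. Pd(PPh3)4 and morpholine in THF at room temperature then transfer the three allyl groups to the amine. The fallback comes back to the route at 17.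

Step 5 (hydride cleavage and acidic unmasking). The acid needed to open the dioxolane acts next to an acid-labile para-alkoxybenzylic alcohol, so C-7 could epimerise, and the β-hydroxy imide could undergo retro-aldol during reduction. The fallback changes the latent aldehyde to a nitrile, which needs no acid and also removes step 3 and the acetal from the boron aldol. It sets out from 4 and 8. Commercial 4-hydroxy-3,5-dimethoxybenzonitrile is alkylated with 4 (K2CO3, MeCN) to the nitrile imide F8. The same boron aldol with 8 gives the nitrile aldol adduct F9. LiBH4 cleaves the imide and leaves the nitrile, giving the nitrile diol F10. DIBAL-H (4 equiv, CH2Cl2, −78 → 0 °C), followed by Rochelle salt and wet silica, reduces the nitrile and hydrolyses the aldimine. The fallback comes back to the route at 12.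

**Further compounds**
F1 | step 8 | (2R)-5,7-bis(benzyloxy)-2-[4-({(1R,2R)-1-[4-(benzyloxy)phenyl]-1,3-dihydroxypropan-2-yl}oxy)-3,5-dimethoxyphenyl]-2,3-dihydro-4H-chromen-4-one | COc1cc([C@H]2CC(=O)c3c(OCc4ccccc4)cc(OCc4ccccc4)cc3O2)cc(OC)c1O[C@H](CO)[C@H](O)c1ccc(OCc2ccccc2)cc1
F2 | step 9 | (4S)-3-{(2S,3R)-3-[4-(allyloxy)phenyl]-2-[4-(1,3-dioxolan-2-yl)-2,6-dimethoxyphenoxy]-3-hydroxypropanoyl}-4-benzyl-1,3-oxazolidin-2-one | COc1cc(C2OCCO2)cc(OC)c1O[C@H](C(=O)N1[C@@H](Cc2ccccc2)COC1=O)[C@H](O)c1ccc(OCC=C)cc1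
F3 | step 9 | (1R,2R)-1-[4-(allyloxy)phenyl]-2-[4-(1,3-dioxolan-2-yl)-2,6-dimethoxyphenoxy]propane-1,3-diol | COc1cc(C2OCCO2)cc(OC)c1O[C@H](CO)[C@H](O)c1ccc(OCC=C)cc1
F4 | step 9 | 4-{[(1R,2R)-1-[4-(allyloxy)phenyl]-1,3-dihydroxypropan-2-yl]oxy}-3,5-dimethoxybenzaldehyde | COc1cc(C=O)cc(OC)c1O[C@H](CO)[C@H](O)c1ccc(OCC=C)cc1
F5 | step 9 | 1-[2-hydroxy-4,6-bis(allyloxy)phenyl]ethan-1-one | CC(=O)c1c(O)cc(OCC=C)cc1OCC=C
F6 | step 9 | (E)-1-[2,4-bis(allyloxy)-6-hydroxyphenyl]-3-[4-({(1R,2R)-1-[4-(allyloxy)phenyl]-1,3-dihydroxypropan-2-yl}oxy)-3,5-dimethoxyphenyl]prop-2-en-1-one | COc1cc(/C=C/C(=O)c2c(O)cc(OCC=C)cc2OCC=C)cc(OC)c1O[C@H](CO)[C@H](O)c1ccc(OCC=C)cc1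
F7 | step 9 | (2S)-5,7-bis(allyloxy)-2-[4-({(1R,2R)-1-[4-(allyloxy)phenyl]-1,3-dihydroxypropan-2-yl}oxy)-3,5-dimethoxyphenyl]-2,3-dihydro-4H-chromen-4-one | COc1cc([C@@H]2CC(=O)c3c(OCC=C)cc(OCC=C)cc3O2)cc(OC)c1O[C@H](CO)[C@H](O)c1ccc(OCC=C)cc1
F8 | step 5 | (4S)-4-benzyl-3-[2-(4-cyano-2,6-dimethoxyphenoxy)acetyl]-1,3-oxazolidin-2-one | COc1cc(C#N)cc(OC)c1OCC(=O)N1[C@@H](Cc2ccccc2)COC1=O
F9 | step 5 | (4S)-4-benzyl-3-{(2S,3R)-3-[4-(benzyloxy)phenyl]-2-(4-cyano-2,6-dimethoxyphenoxy)-3-hydroxypropanoyl}-1,3-oxazolidin-2-one | COc1cc(C#N)cc(OC)c1O[C@H](C(=O)N1[C@@H](Cc2ccccc2)COC1=O)[C@H](O)c1ccc(OCc2ccccc2)cc1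
F10 | step 5 | 4-{[(1R,2R)-1-[4-(benzyloxy)phenyl]-1,3-dihydroxypropan-2-yl]oxy}-3,5-dimethoxybenzonitrile | COc1cc(C#N)cc(OC)c1O[C@H](CO)[C@H](O)c1ccc(OCc2ccccc2)cc1
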